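A direct plan would close ring C last: aldol addition of the enolate of the brominated ring A methyl ketone A2 to the geranylated ring B aldehyde A1, oxidation to the 1,3-diketone A3, two reductions in sequence to the anti-1,3-diol A4, copper-mediated closure of the O1–C8a aryl ether to the flavan-4-ol A5, reoxidation at C4 and removal of the acetals.
Weakest point (a), the redox detour from the aldol to the flavanone: the C2 carbinol would be made racemic, oxidised away and reduced again, and a C4 carbinol would be set only to be oxidised, so five steps would add no skeletal bond.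
Weakest point (b), the enantioselective reduction of A3: it would have to tell two aryl ketones of a largely enolised 1,3-diketone apart, so both the site of reduction and the ee at C2 would rest on a modest steric bias.
Weakest point (c), the aryl ether closure of A4: a hot, basic copper coupling late in the route, on a benzylic diol with four acetals, where hydrodebromination and elimination would compete; the run-up to A1 and A2 would add an acetal on and off the aldehyde and a Friedel–Crafts acylation of uncertain site.

**Retrosynthetic overview**
Key disconnection: C2–C1′, the one bond that joins ring B to the heterocycle and whose carbon is the only stereocentre; it is made by enantioselective rhodium-catalysed 1,4-addition of the ring B boronic acid 8 to the flat, achiral 5,7-dioxygenated chromone 12.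
Ring order: ring A is bought (2′,4′,6′-trihydroxyacetophenone), ring C is closed first at O1–C2 (enaminone to chromone), ring B is attached last.
Ring B half: two C–H functionalisations of protected catechol, ortho-lithiation/geranylation at C3′ and sterically governed iridium C–H borylation at C1′, with no halogen and no aldehyde to mask.
Design gain: C2 is set once, by the catalyst, in the bond-forming step; C4 keeps its ketone oxidation state throughout, no diketone has to be differentiated and no aryl ether is closed under hot base.

Key step: step 6

Remark: ring A carries ethoxymethyl and ring B methoxymethyl acetals; both kinds are expected to leave under the same acid conditions in step 7.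
Remark: the sense of induction in step 6 is assigned by analogy with cyclohex-2-enone; it would be checked on the first run, and the (R,R)-diene would be used instead if the opposite sense were found.

Step 1
Reactants: 1 catechol
Product: 2 1,2-bis(methoxymethoxy)benzene
Conditions: NaH, MOMCl, DMF, 0 °C to rt
Reagents that add atoms: chloromethyl methyl ether (MOMCl), COCCl
Why: Williamson-type O-alkylation of both phenols gives acetals that direct ortho-lithiation, should survive organolithium, iridium and aqueous rhodium conditions, and leave in mild acid.

Step 2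
Reactants: 2 1,2-bis(methoxymethoxy)benzene; 3 geranyl bromide
Product: 6 1-[(2E)-3,7-dimethylocta-2,6-dien-1-yl]-2,3-bis(methoxymethoxy)benzene, via aryllithium 4 (not isolated), via arylcopper 5 (not isolated)
Conditions: n-BuLi, TMEDA, THF, −78 to 0 °C; CuBr·SMe2, −40 °C; 3, −40 to 0 °C
Reagents that add atoms: none
Why: Directed ortho-metalation next to an acetal oxygen (the two ortho positions are equivalent by symmetry), then transmetalation to an arylcopper that alkylates the primary allylic bromide in SN2 fashion, which should keep the E alkene and avoid the branched SN2′ product.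

Step 3
Reactants: 6 1-geranyl-2,3-bis(methoxymethoxy)benzene
Product: 8 [3-geranyl-4,5-bis(methoxymethoxy)phenyl]boronic acid, via pinacol boronate 7 (not isolated)
Conditions: [Ir(OMe)(cod)]2 (1.5 mol%), 4,4′-di-tert-butyl-2,2′-bipyridine (3 mol%), B2pin2 (1.0 equiv), THF, 60 °C; then NaIO4, NH4OAc, THF/H2O, rt
Reagents that add atoms: bis(pinacolato)diboron, CC1(C)OB(B2OC(C)(C)C(C)(C)O2)OC1(C)C; water, O
Why: Sterically governed iridium-catalysed aromatic C–H borylation (Ishiyama–Miyaura–Hartwig) should take the only ring C–H without an ortho substituent, which is the future C1′ (para to one acetal oxygen, meta to the geranyl group); buffered periodate cleavage of the released pinacol then frees the boronic acid without touching acetals or alkenes.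

Step 4
Reactants: 9 2′,4′,6′-trihydroxyacetophenone
Product: 10 1-[2,4-bis(ethoxymethoxy)-6-hydroxyphenyl]ethan-1-one
Conditions: EtOCH2Cl (2.2 equiv), i-Pr2NEt, CH2Cl2, 0 °C to rt
Reagents that add atoms: chloromethyl ethyl ether, CCOCCl
Why: O-alkylation with an amine base should stop at the bis-acetal, because the last phenol is held in a hydrogen bond to the acetyl carbonyl; this free hydroxyl is the one needed to close ring C.

Step 5
Reactants: 10 1-[2,4-bis(ethoxymethoxy)-6-hydroxyphenyl]ethan-1-one
Product: 12 5,7-bis(ethoxymethoxy)-4H-chromen-4-one, via enaminone 11 (not isolated)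
Conditions: Me2NCH(OMe)2, toluene, 95 °C; then AcOH, 50 °C
Reagents that add atoms: N,N-dimethylformamide dimethyl acetal, COC(OC)N(C)C
Why: Condensation of the methyl ketone with the amide acetal gives the vinylogous amide, and weak acid promotes addition of the phenol to its β-carbon and loss of dimethylamine (ring C closes at O1–C2 by addition–elimination); acetic acid should be too weak to exchange the aryl acetals.

Step 6
Reactants: 12 5,7-bis(ethoxymethoxy)-4H-chromen-4-one; 8 [3-geranyl-4,5-bis(methoxymethoxy)phenyl]boronic acid
Product: 13 (2S)-5,7-bis(ethoxymethoxy)-2-[3-geranyl-4,5-bis(methoxymethoxy)phenyl]chroman-4-one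
Conditions: [RhCl(C2H4)2]2 (2.5 mol%), (1S,4S)-2,5-diphenylbicyclo[2.2.2]octa-2,5-diene (5.5 mol%), KOH (10 mol%), 8 (1.6 equiv), 1,4-dioxane/H2O (10:1), 40 °C
Reagents that add atoms: none
Why: Hayashi–Miyaura reaction: the hydroxo complex of monovalent rhodium with the chiral diene takes the aryl group from 8 by transmetalation, the aryl–rhodium bond adds syn across C2=C3 of 12 (the step that fixes C2), and water protonates the resulting oxa-π-allyl rhodium enolate at C3, which returns the hydroxo complex. The closest known reaction type is the rhodium/chiral diene (or bisphosphine) 1,4-addition of arylboronic acids to chromones, which gives 2-arylchroman-4-ones. No ring is closed here (ring C is already present from step 5); the step forms the C2–C1′ bond that joins the two halves and creates the only stereocentre. C2 is controlled by the C2-symmetric diene alone, since 12 is flat and achiral: the (S,S)-ligand, which gives (S)-3-arylcyclohexanones from cyclohex-2-enone, should deliver the aryl group to the Re face of C2 (O1 takes the place of the ring CH2), which is 2S. The step needs 1,4- over 1,2-addition and no second arylation of the product ketone, which the vinylogous ester character of 12, the mild temperature and a stop at full conversion should secure, and it needs C2 to stay fixed afterwards, which the near-neutral medium should secure (only catalytic hydroxide, and both ring A oxygens capped so that no keto-phenolate can chelate rhodium or open ring C by elimination). The isolated trisubstituted alkenes of the geranyl chain are no acceptors for an aryl–rhodium bond, and the boron-bearing carbon of 8 has two ortho hydrogens, so transmetalation is unhindered.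

Step 7
Reactants: 13 (2S)-tetra-acetal flavanone
Product: 14 Isonymphaeol B
Conditions: HCl (1 M in MeOH), 40 °C, stopped at full conversion
Reagents that add atoms: none
Why: Acid-catalysed acetal exchange with methanol should free the four phenols under conditions too mild for hydration or cyclisation of the geranyl alkenes, and C2 is not epimerised because no base is present.

**Compound list**

1 | catechol | Oc1ccccc1O | starting material
2 | 1,2-bis(methoxymethoxy)benzene | COCOc1ccccc1OCOC | intermediate
3 | geranyl bromide, (2E)-1-bromo-3,7-dimethylocta-2,6-diene | CC(C)=CCC/C(C)=C/CBr | starting material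
4 | [2,3-bis(methoxymethoxy)phenyl]lithium | [Li]c1cccc(OCOC)c1OCOC | intermediate
5 | [2,3-bis(methoxymethoxy)phenyl]copper (ArCu, monovalent copper) | [Cu]c1cccc(OCOC)c1OCOC | intermediate
6 | 1-[(2E)-3,7-dimethylocta-2,6-dien-1-yl]-2,3-bis(methoxymethoxy)benzene | CC(C)=CCC/C(C)=C/Cc1cccc(OCOC)c1OCOC | intermediate
7 | 2-[3-geranyl-4,5-bis(methoxymethoxy)phenyl]-4,4,5,5-tetramethyl-1,3,2-dioxaborolane | CC(C)=CCC/C(C)=C/Cc1cc(B2OC(C)(C)C(C)(C)O2)cc(OCOC)c1OCOC | intermediate
8 | [3-geranyl-4,5-bis(methoxymethoxy)phenyl]boronic acid | CC(C)=CCC/C(C)=C/Cc1cc(B(O)O)cc(OCOC)c1OCOC | intermediate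
9 | 2′,4′,6′-trihydroxyacetophenone | CC(=O)c1c(O)cc(O)cc1O | starting material
10 | 1-[2,4-bis(ethoxymethoxy)-6-hydroxyphenyl]ethan-1-one | CC(=O)c1c(O)cc(OCOCC)cc1OCOCC | intermediate
11 | (2E)-1-[2,4-bis(ethoxymethoxy)-6-hydroxyphenyl]-3-(dimethylamino)prop-2-en-1-one | CN(C)/C=C/C(=O)c1c(O)cc(OCOCC)cc1OCOCC | intermediate
12 | 5,7-bis(ethoxymethoxy)-4H-chromen-4-one | O=c1ccoc2cc(OCOCC)cc(OCOCC)c12 | intermediate
13 | (2S)-5,7-bis(ethoxymethoxy)-2-[3-geranyl-4,5-bis(methoxymethoxy)phenyl]chroman-4-one | CC(C)=CCC/C(C)=C/Cc1cc([C@@H]2CC(=O)c3c(OCOCC)cc(OCOCC)cc3O2)cc(OCOC)c1OCOC | intermediate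
14 | Isonymphaeol B, (2S)-2-(3-geranyl-4,5-dihydroxyphenyl)-5,7-dihydroxychroman-4-one | CC(C)=CCC/C(C)=C/Cc1cc([C@@H]2CC(=O)c3c(O)cc(O)cc3O2)cc(O)c1O | target

**Step count and risks**
Total: 7 steps. Longest linear sequence: 5 steps (steps 1, 2, 3, 6, 7); steps 4 and 5 form the second branch.

Steps most likely to fail:

1. Step 6. The process at risk is incomplete enantioface control, or erosion of ee after the addition through opening of the rhodium enolate to the chalcone phenoxide and reclosure; protodeboronation could also outrun the addition to the electron-rich chromone. Fallback, from 12 and 8 back to 13: the addition would be run with the achiral catalyst [Rh(OH)(cod)]2 in dioxane/H2O to give the racemic flavanone F1. F1 would then be resolved kinetically by Noyori–Ikariya transfer hydrogenation with RuCl[(R,R)-TsDPEN](p-cymene) and HCO2H/Et3N, stopped near half conversion. This catalyst forms (4R) carbinols from aryl ketones of this type and delivers hydride anti to the 2-aryl group, so it should consume the (2R) enantiomer as the cis-(2R,4R)-flavan-4-ol F2 and leave (2S)-13, which is separated by chromatography and rejoins the route at 13.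

2. Step 3. The process at risk is hydroboration or vinylic and allylic C–H borylation of the geranyl chain by the iridium boryl species in competition with the aromatic C–H bond. Fallback, from 2 back to 7: the borylation would be done before the alkenes are present. Lithiation of 2 as in step 2 (via 4) and quench with I2 should give 3-iodo-1,2-bis(methoxymethoxy)benzene F3, and the same iridium borylation (aryl iodides are tolerated) should give the iodo pinacol boronate F4. Iodine–magnesium exchange with i-PrMgCl·LiCl in THF at −78 °C, where a pinacol boronate survives, would give the arylmagnesium chloride F5, and its coupling with 3 under CuBr·SMe2 catalysis (10 mol%) would give 7, which enters the periodate stage of step 3.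

3. Step 7. The process at risk is acid-mediated cyclisation of the geranyl chain onto the freed 4′-hydroxyl (chroman formation), or addition of HCl or methanol to the trisubstituted alkenes, before the last acetal has gone. Fallback, from 13 back to 14: the Brønsted acid would be replaced by acetal-to-silyl ether exchange. Me3SiOTf and 2,2′-bipyridyl in CH2Cl2 at 0 °C should convert the four aryl acetals of 13 into the tetrakis(trimethylsilyl) ether F6, with the acetal carbons leaving as N-alkoxymethyl bipyridinium salts. Water at neutral pH then hydrolyses F6 to 14.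

**Further compounds**
F1 | step 6 | racemic 5,7-bis(ethoxymethoxy)-2-[3-geranyl-4,5-bis(methoxymethoxy)phenyl]chroman-4-one | CC(C)=CCC/C(C)=C/Cc1cc(C2CC(=O)c3c(OCOCC)cc(OCOCC)cc3O2)cc(OCOC)c1OCOC
F2 | step 6 | (2R,4R)-5,7-bis(ethoxymethoxy)-2-[3-geranyl-4,5-bis(methoxymethoxy)phenyl]chroman-4-ol (2,4-cis) | CC(C)=CCC/C(C)=C/Cc1cc([C@H]2C[C@@H](O)c3c(OCOCC)cc(OCOCC)cc3O2)cc(OCOC)c1OCOC
F3 | step 3 | 3-iodo-1,2-bis(methoxymethoxy)benzene | COCOc1cccc(I)c1OCOC
F4 | step 3 | 2-[3-iodo-4,5-bis(methoxymethoxy)phenyl]-4,4,5,5-tetramethyl-1,3,2-dioxaborolane | COCOc1cc(B2OC(C)(C)C(C)(C)O2)cc(I)c1OCOC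
F5 | step 3 | [2,3-bis(methoxymethoxy)-5-(4,4,5,5-tetramethyl-1,3,2-dioxaborolan-2-yl)phenyl]magnesium chloride | COCOc1cc(B2OC(C)(C)C(C)(C)O2)cc([Mg]Cl)c1OCOC
F6 | step 7 | (2S)-2-[3-geranyl-4,5-bis(trimethylsilyloxy)phenyl]-5,7-bis(trimethylsilyloxy)chroman-4-one | CC(C)=CCC/C(C)=C/Cc1cc([C@@H]2CC(=O)c3c(O[Si](C)(C)C)cc(O[Si](C)(C)C)cc3O2)cc(O[Si](C)(C)C)c1O[Si](C)(C)C
A1 | direct plan | 3-geranyl-4,5-bis(methoxymethoxy)benzaldehyde | CC(C)=CCC/C(C)=C/Cc1cc(C=O)cc(OCOC)c1OCOC
A2 | direct plan | 1-[2-bromo-4,6-bis(methoxymethoxy)phenyl]ethan-1-one | CC(=O)c1c(Br)cc(OCOC)cc1OCOC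
A3 | direct plan | 1-[2-bromo-4,6-bis(methoxymethoxy)phenyl]-3-[3-geranyl-4,5-bis(methoxymethoxy)phenyl]propane-1,3-dione | CC(C)=CCC/C(C)=C/Cc1cc(C(=O)CC(=O)c2c(Br)cc(OCOC)cc2OCOC)cc(OCOC)c1OCOC
A4 | direct plan | (1S,3S)-1-[2-bromo-4,6-bis(methoxymethoxy)phenyl]-3-[3-geranyl-4,5-bis(methoxymethoxy)phenyl]propane-1,3-diol | CC(C)=CCC/C(C)=C/Cc1cc([C@@H](O)C[C@H](O)c2c(Br)cc(OCOC)cc2OCOC)cc(OCOC)c1OCOC
A5 | direct plan | (2S,4S)-2-[3-geranyl-4,5-bis(methoxymethoxy)phenyl]-5,7-bis(methoxymethoxy)chroman-4-ol | CC(C)=CCC/C(C)=C/Cc1cc([C@@H]2C[C@H](O)c3c(OCOC)cc(OCOC)cc3O2)cc(OCOC)c1OCOC
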